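**Retrosynthetic overview**

1. Target ⇐ racemic flavanone by a 2,3-aryl shift (the isoflavone synthase event), telescoped with loss of both MOM groups.
2. Flavanone ⇐ 2'-hydroxychalcone by 6-endo oxa-Michael closure of ring C (the chalcone isomerase event) ⇐ Claisen–Schmidt union of a ring A acetophenone and a ring B/D aldehyde.
3. Ring B/D aldehyde ⇐ 2,4-dihydroxy-5-methoxybenzaldehyde + prenal; ring D closes by oxa-6π electrocyclisation of the ortho-quinone methide that dehydrogenation of a 3-prenylphenol is thought to give in the plant.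
4. Ring order: D (pyran) first, on the aldehyde, where the chelated 2-OH fixes the regiochemistry; then C (pyranone); the aryl shift comes last.

Assumption: the target has no stereocentre, so it is made as the achiral compound drawn; the flavanone-type intermediates are racemic and their one stereocentre is erased in the last step.

**Route**

Step 1
Reactants: 1 2,4-dihydroxy-5-methoxybenzaldehyde; 2 3-methylbut-2-enal (prenal)
Product: 4 5-hydroxy-8-methoxy-2,2-dimethyl-2H-chromene-6-carbaldehyde, via ortho-quinone methide 3 (not isolated)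
Conditions: 2 (1.5 equiv), ethylenediammonium diacetate (10 mol%), xylene, 140 °C
Reagents that add atoms: none
Why: Knoevenagel-type C-alkylation at C3 (the only free position activated by both hydroxyls) and loss of water give the ortho-quinone methide, whose oxa-6π electrocyclisation closes ring D through O4 because the 2-OH stays hydrogen-bonded to the aldehyde.

Step 2
Reactants: 4 5-hydroxy-8-methoxy-2,2-dimethyl-2H-chromene-6-carbaldehyde
Product: 5 8-methoxy-5-(methoxymethoxy)-2,2-dimethyl-2H-chromene-6-carbaldehyde
Conditions: NaH, MOMCl, DMF, 0 °C to rt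
Reagents that add atoms: chloromethyl methyl ether (MOMCl), COCCl
Why: Williamson-type O-alkylation of the fully deprotonated chelated phenol installs an acetal that survives the basic aldol, keeps the para-methoxyphenol from being oxidised to a quinone in step 5 and is removed in the final acidic stage.

Step 3
Reactants: 6 1-(2,4-dihydroxyphenyl)ethanone (2,4-dihydroxyacetophenone)
Product: 7 1-[2-hydroxy-4-(methoxymethoxy)phenyl]ethanone
Conditions: MOMCl (1.1 equiv), K2CO3, acetone, rt
Reagents that add atoms: chloromethyl methyl ether (MOMCl), COCCl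
Why: Regioselective Williamson-type O-alkylation caps the accessible 4-OH while the 2-OH, locked in a hydrogen bond to the acetyl group, stays free for ring C closure.

Step 4
Reactants: 5 8-methoxy-5-(methoxymethoxy)-2,2-dimethyl-2H-chromene-6-carbaldehyde; 7 1-[2-hydroxy-4-(methoxymethoxy)phenyl]ethanone
Product: 9 racemic 7-(methoxymethoxy)-2-[8-methoxy-5-(methoxymethoxy)-2,2-dimethyl-2H-chromen-6-yl]-2,3-dihydro-4H-chromen-4-one, via chalcone 8 (not isolated)
Conditions: KOH (50% aq), EtOH, rt; then AcOH (1 equiv per KOH), reflux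
Reagents that add atoms: none
Why: Claisen–Schmidt aldol condensation gives the (E)-chalcone and the acetate-buffered 6-endo oxa-Michael addition of the 2'-phenol closes ring C under equilibrium control (recovered chalcone is recycled), with C2 formed racemic and destroyed in step 5.

Step 5
Reactants: 9 racemic 7-(methoxymethoxy)-2-[8-methoxy-5-(methoxymethoxy)-2,2-dimethyl-2H-chromen-6-yl]-2,3-dihydro-4H-chromen-4-one
Product: 12 7-hydroxy-3-(5-hydroxy-8-methoxy-2,2-dimethyl-2H-chromen-6-yl)-4H-chromen-4-one, via silyl enol ether 10 (not isolated), via bis-MOM isoflavone 11 (not isolated)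
Conditions: TMSOTf (1.1 equiv), Et3N (1.1 equiv), CH2Cl2, 0 °C; then PhI(OH)OTs (1.0 equiv), CH2Cl2/MeCN, −40 to 0 °C; then 3 M HCl, MeOH, 50 °C
Reagents that add atoms: none
Why: Proposed new method: the trimethylsilyl enol ether is orders of magnitude more nucleophilic than the chromene double bond or the alkoxy-arene, so one equivalent of the trivalent iodine reagent is taken up at C3 at low temperature; the anti-periplanar, electron-rich C2 aryl group then shifts to C3 as iodobenzene leaves and the C2 oxocarbenium ion loses H-3 to give the isoflavone; the closest known reactions are the 2,3-aryl shift of flavanones to isoflavones with PhI(OH)OTs in hot MeCN and the alpha-oxidation of silyl enol ethers with the same reagent, and the last stage is an ordinary acid-catalysed acetal exchange that removes both MOM groups.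

**Compound list**

1 | 2,4-dihydroxy-5-methoxybenzaldehyde | COc1cc(C=O)c(O)cc1O | starting material
2 | 3-methylbut-2-enal (prenal) | CC(C)=CC=O | starting material
3 | (Z)-2-hydroxy-5-methoxy-3-(3-methylbut-2-en-1-ylidene)-4-oxocyclohexa-1,5-diene-1-carbaldehyde (ortho-quinone methide) | O=C1C(OC)=CC(C=O)=C(O)/C1=C/C=C(C)C | intermediate
4 | 5-hydroxy-8-methoxy-2,2-dimethyl-2H-chromene-6-carbaldehyde | COc1cc(C=O)c(O)c2c1OC(C)(C)C=C2 | intermediate
5 | 8-methoxy-5-(methoxymethoxy)-2,2-dimethyl-2H-chromene-6-carbaldehyde | COCOc1c(C=O)cc(OC)c2OC(C)(C)C=Cc12 | intermediate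
6 | 1-(2,4-dihydroxyphenyl)ethanone | CC(=O)c1ccc(O)cc1O | starting material
7 | 1-[2-hydroxy-4-(methoxymethoxy)phenyl]ethanone | CC(=O)c1ccc(OCOC)cc1O | intermediate
8 | (E)-1-[2-hydroxy-4-(methoxymethoxy)phenyl]-3-[8-methoxy-5-(methoxymethoxy)-2,2-dimethyl-2H-chromen-6-yl]prop-2-en-1-one (chalcone) | COCOc1ccc(C(=O)/C=C/c2cc(OC)c3OC(C)(C)C=Cc3c2OCOC)c(O)c1 | intermediate
9 | racemic 7-(methoxymethoxy)-2-[8-methoxy-5-(methoxymethoxy)-2,2-dimethyl-2H-chromen-6-yl]-2,3-dihydro-4H-chromen-4-one (flavanone, C2 undefined) | COCOc1ccc2C(=O)CC(Oc2c1)c1cc(OC)c2OC(C)(C)C=Cc2c1OCOC | intermediate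
10 | racemic trimethyl({7-(methoxymethoxy)-2-[8-methoxy-5-(methoxymethoxy)-2,2-dimethyl-2H-chromen-6-yl]-2H-chromen-4-yl}oxy)silane (silyl enol ether, C2 undefined) | COCOc1ccc2C(O[Si](C)(C)C)=CC(Oc2c1)c1cc(OC)c2OC(C)(C)C=Cc2c1OCOC | intermediate
11 | 7-(methoxymethoxy)-3-[8-methoxy-5-(methoxymethoxy)-2,2-dimethyl-2H-chromen-6-yl]-4H-chromen-4-one (bis-MOM isoflavone) | COCOc1ccc2c(c1)occ(-c1cc(OC)c3OC(C)(C)C=Cc3c1OCOC)c2=O | intermediate
12 | 7-hydroxy-3-(5-hydroxy-8-methoxy-2,2-dimethyl-2H-chromen-6-yl)-4H-chromen-4-one | COc1cc(-c2coc3cc(O)ccc3c2=O)c(O)c2c1OC(C)(C)C=C2 | target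

**Step count and risks**

Total step count: 5. Longest linear sequence: 4 (steps 1, 2, 4, 5; step 3 runs in parallel).

Most likely to fail, step 5: the trivalent iodine reagent may attack the chromene double bond or the electron-rich ring B, and the C3 intermediate may lose H-2 to give the flavone or be tosyloxylated instead of rearranging. The fallback is a 1,2-shift that never exposes the chromene to an electrophilic oxidant. It sets out from chalcone 8, isolated by working up step 4 before the acetic acid stage, and comes back to the route at target 12. The chelated phenol of 8 is capped (NaH, MOMCl, DMF) to give the tris-MOM chalcone F1. Its enone alone is epoxidised by the nucleophilic oxidant (H2O2, NaOH, MeOH/acetone, 0 °C) to the racemic trans-epoxide F2. BF3·OEt2 in CH2Cl2 at −20 °C opens F2 at the benzylic carbon and the aroyl group shifts, giving the beta-keto aldehyde F3. 3 M HCl in MeOH at 50 °C then strips the three MOM groups and closes ring C by condensation of the freed 2-hydroxyl with the aldehyde, giving 12.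

Second, step 4: the very electron-rich ring B stabilises the chalcone, so the oxa-Michael equilibrium may leave much 8 uncyclised. The fallback closes ring C under kinetic control. It sets out from aldehyde 5 and acetophenone 7 and comes back at flavanone 9. The dianion of 7 (LiN(i-Pr)2, 2.2 equiv, THF, −78 °C) adds to 5 without dehydration to give the racemic beta-hydroxy ketone F4. Mitsunobu etherification (PPh3, diisopropyl azodicarboxylate, THF, 0 °C) then joins the phenol oxygen to the benzylic carbon irreversibly, giving 9.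

Third, step 1: the formyl-deactivated resorcinol may react sluggishly, prenal may oligomerise, and some closure through O2 cannot be excluded. The fallback fixes the pyran oxygen before the ring is made. It sets out from aldehyde 1 and comes back at chromene aldehyde 4. The non-chelated 4-OH of 1 is alkylated with 3-chloro-3-methylbut-1-yne (K2CO3, KI, acetone, reflux) to the aryl propargyl ether F5. Heating F5 in N,N-diethylaniline at 190 °C triggers propargyl Claisen rearrangement to C3 (the only free ortho position), a 1,5-hydrogen shift to the same ortho-quinone methide 3 and oxa-6π closure, which can only give 4.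

**Further compounds**

F1 | step 5 | (E)-1-[2,4-bis(methoxymethoxy)phenyl]-3-[8-methoxy-5-(methoxymethoxy)-2,2-dimethyl-2H-chromen-6-yl]prop-2-en-1-one (tris-MOM chalcone) | COCOc1ccc(C(=O)/C=C/c2cc(OC)c3OC(C)(C)C=Cc3c2OCOC)c(OCOC)c1
F2 | step 5 | racemic trans-[2,4-bis(methoxymethoxy)phenyl]{3-[8-methoxy-5-(methoxymethoxy)-2,2-dimethyl-2H-chromen-6-yl]oxiran-2-yl}methanone (one enantiomer drawn) | COCOc1ccc(C(=O)[C@@H]4O[C@H]4c2cc(OC)c3OC(C)(C)C=Cc3c2OCOC)c(OCOC)c1
F3 | step 5 | racemic 3-[2,4-bis(methoxymethoxy)phenyl]-2-[8-methoxy-5-(methoxymethoxy)-2,2-dimethyl-2H-chromen-6-yl]-3-oxopropanal (beta-keto aldehyde) | COCOc1ccc(C(=O)C(C=O)c2cc(OC)c3OC(C)(C)C=Cc3c2OCOC)c(OCOC)c1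
F4 | step 4 | racemic 3-hydroxy-1-[2-hydroxy-4-(methoxymethoxy)phenyl]-3-[8-methoxy-5-(methoxymethoxy)-2,2-dimethyl-2H-chromen-6-yl]propan-1-one (beta-hydroxy ketone) | COCOc1ccc(C(=O)CC(O)c2cc(OC)c3OC(C)(C)C=Cc3c2OCOC)c(O)c1
F5 | step 1 | 2-hydroxy-5-methoxy-4-[(2-methylbut-3-yn-2-yl)oxy]benzaldehyde (aryl propargyl ether) | COc1cc(C=O)c(O)cc1OC(C)(C)C#C
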